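The data are simulated with constants of no real substance; the scatter is artificial.

How much of the starting material has reacted by 30 h in south and in east, and does the extra scavenger in east count for anything?

the same everywhere: starting material 14 mM; free enzyme 1.4 µM
- Wednesday's: second substrate 8.4 mM; scavenger 14 mM; run made earlier
- Tuesday's: second substrate 8.4 mM; scavenger 18 mM; run made earlier
- south: second substrate 8.40 mM; scavenger 17.0 mM; time 30 h
- east: second substrate 8.40 mM; scavenger 22.0 mM; time 30 h

- Wednesday's (time / h: starting material / %, target / %): 1.50: 91.6, 8.5; 5.00: 73.6, 25.0; 8.00: 61.7, 38.2; 12.0: 47.9, 50.9; 20.0: 39.4, 59.6; 25.0: 39.1, 59.9; 30.0: 39.9, 59.6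
- Tuesday's (time / h: starting material / %, target / %): 1.50: 91.0, 8.6; 5.00: 73.5, 25.3; 8.00: 61.8, 38.0; 12.0: 48.0, 51.6; 20.0: 39.5, 60.4; 25.0: 38.9, 59.7; 30.0: 38.8, 60.2

(each reading ± 0.3 percentage points)

- part of the starting material that has reacted at the end, south
- part of the starting material that has reacted at the end, east
- what raising the concentration of scavenger from its lowest to its highest value here does to the part of the starting material that has reacted (changes below 5 percentage points count as none) (it rises / it falls / no change)



I start from the plain case of one second substrate for each starting material. Then 8.40 mM against 14 mM gives 60.0 %. This ratio is the ceiling, the share of the charged starting material that the second substrate, the limiting reagent, can carry to target. Next comes time. Wednesday's run made 25.0 % of target in 5.00 h, and at that steady pace the ceiling is 12.0 h away, which is shorter than 30 h. The pace does slacken: its target reads 50.9 % at 12.0 h. Its starting material reads 39.4 % at 20.0 h and 39.9 % at 30.0 h, level within the scatter. Then comes scavenger. Going from 14 mM on Wednesday to 18 mM on Tuesday moves the starting material at 12.0 h by 0.1 percentage points, against a scatter of 0.3 points. South lies between those charges and east lies above them, so east is a stretch, but I expect no change.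

The weak link is that the ceiling counts target, while the question counts starting material gone. So I reforge it. At 30.0 h, starting material and target fall short of the whole by 0.5 points in Wednesday's run and 1 point in Tuesday's, on average 0.75 points, a rough figure with 0.3 points on each reading. The ceiling plus that loss gives 60.8 % for both flasks.

The forecast gives 60.5 % for south and 60.5 % for east, a little below my figure, and no change, reasoning that “the second substrate runs out”. The flask gives 61.0 % in south and 61.0 % in east, a change of 0 points: no change.

    starting material + free enzyme ⇌ first complex (K = 26.7 M⁻¹, k = 1.84 × 10⁷ M⁻¹ h⁻¹)
    first complex ⇌ loaded enzyme + first product (K = 0.0130 M, k = 2400 h⁻¹)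
    second substrate + loaded enzyme ⇌ second complex (K = 169 M⁻¹, k = 1.46 × 10⁶ M⁻¹ h⁻¹)
    second complex → free enzyme + target (k = 14200 h⁻¹)
    starting material + first product ⇌ idle adduct, settled at all times (K = 150 M⁻¹)
    scavenger + first product → scavenged by-product (k = 2210 M⁻¹ h⁻¹)
    2 starting material → self-condensation product (k = 0.0377 M⁻¹ h⁻¹)

East ends with 0 % of its second substrate left and 60.0 % target, level with its ceiling of 60.0 %, while 0.975 % of the starting material sits in self-condensation product, which holds two starting material each. A neighbour of east charged with 2.1 mM of second substrate has a ceiling of 15.0 %. That neighbour ends with 0 % of its second substrate left, 15.0 % target and 2.28 % in self-condensation product, more than east holds, and the part of its starting material that has reacted comes to 17.3 %.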